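**Plan**

Locants: flavanone numbering (O1, C2, C3, C4, C4a, C5–C8, C8a; ring A = benzo ring, ring B = aryl on C2, ring C = pyranone); the chain on C8 is C1''–C9'' counted outwards. TBS = tert-butyldimethylsilyl, TBSO = TBS-oxy.
Retrosynthesis cuts, in order: all O–Si bonds; C4–C4a (ring C opens to a 3-aryl-3-aryloxypropanoic acid); O1–C2; a temporary O7–Si–O(C1'') ring and the C1'' carbinol (from the ketone); C3''–C4'' (alkenyl + enone); C2''=C3'' (aldol), back to 2',6'-dihydroxy-4'-methoxyacetophenone.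
Forward: the C8 chain is joined first (aldol condensation, Rh-catalysed alkenyl 1,4-addition, ketone reduction), then a temporary silylene ring is made, the ring B unit is hung on O1, and ring C is closed last.
Enabling feature: until ring C exists, ring A is a 2-substituted 5-methoxyresorcinol in which O1/O7 and C4a/C6 are equivalent pairs. A six-membered O7–Si(t-Bu)2–O–C1'' ring picks one oxygen, masks the acid-labile C1'' carbinol, and leaves one phenol (O1) whose only reachable ortho carbon, C4a, is activated by O1 and the C5 methoxy group (ortho) and by O7 (para).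
Stereocentres: C7'' from phosphoric acid-catalysed propargylation, C3'' from (S)-BINAP–Rh 1,4-addition, C1'' from CBS reduction, C2 from transfer hydrogenation then Mitsunobu inversion; the E-alkene from alkyne hydroboration. The ring closure touches none of them.
All other hydroxyl groups travel as TBS ethers and are released together with the silylene ring in one fluoride step.

Key step: step 17

Remark: the sense of induction of each chiral catalyst is assigned from the accepted model of its reaction class (the mirror-image catalyst would be used if a first run showed the opposite sense); methyl 3-(4-hydroxyphenyl)-3-oxopropanoate is taken as commercially available.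

**Route**

Step 1
Reactants: 1 methyl 3-(4-hydroxyphenyl)propanoate
Product: 2 methyl 3-[4-(TBSO)phenyl]propanoate
Conditions: TBSCl, imidazole, DMF, rt
Reagents that add atoms: TBSCl, CC(C)(C)[Si](C)(C)Cl
Why: Phenol silylation (silyl ether formation) is fast with imidazole and leaves the ester untouched.

Step 2
Reactants: 2 methyl 3-[4-(TBSO)phenyl]propanoate
Product: 3 3-[4-(TBSO)phenyl]propanal
Conditions: i-Bu2AlH, CH2Cl2, −78 °C; aqueous work-up
Reagents that add atoms: none
Why: Partial ester reduction with i-Bu2AlH at low temperature stops at the aluminium hemiacetal, which should give the aldehyde on work-up.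

Step 3
Reactants: 3 3-[4-(TBSO)phenyl]propanal
Product: 4 (3S)-1-[4-(TBSO)phenyl]hex-5-yn-3-ol
Conditions: allenyl-B(pin), (R)-TRIP [(R)-3,3'-bis(2,4,6-triisopropylphenyl)-1,1'-binaphthyl-2,2'-diyl hydrogen phosphate] (10 mol%), 4 Å MS, toluene, −20 °C
Reagents that add atoms: allenylboronic acid pinacol ester, C=C=CB1OC(C)(C)C(C)(C)O1
Why: Chiral phosphoric acid-catalysed propargylation of an aldehyde with an allenylboronate runs through a closed six-membered transition state in which the (R)-phosphate differentiates the aldehyde faces, which should set C7'' as (S).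

Step 4
Reactants: 4 (3S)-1-[4-(TBSO)phenyl]hex-5-yn-3-ol
Product: 5 (3S)-3-(TBSO)-1-[4-(TBSO)phenyl]hex-5-yne
Conditions: TBSOTf, 2,6-lutidine, CH2Cl2, −78 → 0 °C
Reagents that add atoms: TBSOTf, CC(C)(C)[Si](C)(C)OS(=O)(=O)C(F)(F)F
Why: Silylation of the secondary alcohol with the silyl triflate protects C7''–OH for the later silylene and Mitsunobu steps.

Step 5
Reactants: 5 (3S)-3-(TBSO)-1-[4-(TBSO)phenyl]hex-5-yne
Product: 7 [(1E,4S)-4-(TBSO)-6-[4-(TBSO)phenyl]hex-1-en-1-yl]boronic acid, via catechol alkenylboronate 6 (not isolated)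
Conditions: catecholborane, (c-C6H11)2BH (10 mol%), THF, rt; then H2O
Reagents that add atoms: catecholborane, B1Oc2ccccc2O1; water, O
Why: Syn, anti-Markovnikov hydroboration of the terminal alkyne (Brown hydroboration) places boron on the terminal carbon and fixes the E geometry, and hydrolysis of the catechol ester frees the boronic acid.

Step 6
Reactants: 8 methyl 3-(4-hydroxyphenyl)-3-oxopropanoate
Product: 9 allyl 3-(4-hydroxyphenyl)-3-oxopropanoate
Conditions: allyl alcohol (excess), DMAP (cat.), toluene, reflux with removal of MeOH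
Reagents that add atoms: allyl alcohol, C=CCO
Why: DMAP-catalysed transesterification of a β-keto ester is driven by distilling out methanol and installs an ester that can later be cleaved without base, acid or fluoride.

Step 7
Reactants: 9 allyl 3-(4-hydroxyphenyl)-3-oxopropanoate
Product: 10 allyl 3-[4-(TBSO)phenyl]-3-oxopropanoate
Conditions: TBSCl, imidazole, CH2Cl2, 0 °C → rt
Reagents that add atoms: TBSCl, CC(C)(C)[Si](C)(C)Cl
Why: Selective silylation of the phenol (silyl ether formation) gives the protecting group that is removed in the final fluoride step.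

Step 8
Reactants: 10 allyl 3-[4-(TBSO)phenyl]-3-oxopropanoate
Product: 11 allyl (3R)-3-hydroxy-3-[4-(TBSO)phenyl]propanoate
Conditions: RuCl[(R,R)-TsDPEN](p-cymene) (1 mol%), HCO2H/Et3N (5:2), rt
Reagents that add atoms: none
Why: Noyori–Ikariya asymmetric transfer hydrogenation of the aryl ketone, in which the (R,R)-catalyst should deliver hydride to the face that gives the (R)-carbinol, as with acetophenone.

Step 9
Reactants: 12 1-(2,6-dihydroxy-4-methoxyphenyl)ethanone
Product: 13 1-[2,6-bis(allyloxy)-4-methoxyphenyl]ethanone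
Conditions: allyl bromide, K2CO3, DMF, 60 °C
Reagents that add atoms: allyl bromide, C=CCBr
Why: Williamson etherification of both phenols gives ethers that survive enolate, rhodium and borane chemistry and are later removed under neutral conditions.

Step 10
Reactants: 13 1-[2,6-bis(allyloxy)-4-methoxyphenyl]ethanone; 14 4-(TBSO)benzaldehyde
Product: 18 (2E)-1-[2,6-bis(allyloxy)-4-methoxyphenyl]-3-[4-(TBSO)phenyl]prop-2-en-1-one, via lithium enolate 15 (not isolated), via lithium aldolate 16 (not isolated), via β-mesyloxy ketone 17 (not isolated)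
Conditions: LiN(SiMe3)2, THF, −78 °C; 14; then MsCl, Et3N, −78 °C → rt
Reagents that add atoms: none
Why: Directed aldol addition to the non-enolisable aldehyde followed by mesylation and E1cB elimination (aldol condensation) should give the E-enone without the hydroxide that an aryl silyl ether would not survive.

Step 11
Reactants: 18 (2E)-1-[2,6-bis(allyloxy)-4-methoxyphenyl]-3-[4-(TBSO)phenyl]prop-2-en-1-one; 7 [(1E,4S)-4-(TBSO)-6-[4-(TBSO)phenyl]hex-1-en-1-yl]boronic acid
Product: 19 (3R,4E,7S)-1-[2,6-bis(allyloxy)-4-methoxyphenyl]-7-(TBSO)-3,9-bis[4-(TBSO)phenyl]non-4-en-1-one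
Conditions: [Rh(OH)((S)-BINAP)]2 (2.5 mol%), dioxane/H2O (10:1), 40 °C
Reagents that add atoms: none
Why: Hayashi–Miyaura rhodium-catalysed asymmetric 1,4-addition, in which the (S)-BINAP–Rh–alkenyl species adds to the 2si face of the E-enone and should set C3'' as (R) while the alkenyl group keeps its E geometry.

Step 12
Reactants: 19 (3R,4E,7S)-1-[2,6-bis(allyloxy)-4-methoxyphenyl]-7-(TBSO)-3,9-bis[4-(TBSO)phenyl]non-4-en-1-one
Product: 20 (1S,3R,4E,7S)-1-[2,6-bis(allyloxy)-4-methoxyphenyl]-7-(TBSO)-3,9-bis[4-(TBSO)phenyl]non-4-en-1-ol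
Conditions: (R)-2-methyl-CBS-oxazaborolidine (1 equiv), catecholborane, toluene, −78 → −40 °C; MeOH quench
Reagents that add atoms: none
Why: Corey–Bakshi–Shibata reduction with the aryl ring as the large group, so that the (R)-oxazaborolidine should deliver hydride to give the (1''S)-carbinol, while catecholborane does not hydroborate the alkenes at this temperature.

Step 13
Reactants: 20 (1S,3R,4E,7S)-1-[2,6-bis(allyloxy)-4-methoxyphenyl]-7-(TBSO)-3,9-bis[4-(TBSO)phenyl]non-4-en-1-ol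
Product: 21 2-[(1S,3R,4E,7S)-1-hydroxy-7-(TBSO)-3,9-bis[4-(TBSO)phenyl]non-4-en-1-yl]-5-methoxybenzene-1,3-diol
Conditions: Pd(PPh3)4 (5 mol%), morpholine, THF, rt
Reagents that add atoms: none
Why: Tsuji–Trost deallylation, in which the palladium catalyst ionises the aryl allyl ethers and morpholine captures the π-allyl, under near-neutral conditions that the benzylic carbinol and silyl ethers tolerate.

Step 14
Reactants: 21 2-[(1S,3R,4E,7S)-1-hydroxy-7-(TBSO)-3,9-bis[4-(TBSO)phenyl]non-4-en-1-yl]-5-methoxybenzene-1,3-diol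
Product: 22 (4S)-2,2-di-tert-butyl-7-methoxy-4-[(2R,3E,6S)-6-(TBSO)-2,8-bis[4-(TBSO)phenyl]oct-3-en-1-yl]-4H-1,3,2-benzodioxasilin-5-ol
Conditions: t-Bu2Si(OTf)2 (1.05 equiv), 2,6-lutidine, CH2Cl2, −78 → 0 °C
Reagents that add atoms: di-tert-butylsilyl bis(trifluoromethanesulfonate), CC(C)(C)[Si](OS(=O)(=O)C(F)(F)F)(OS(=O)(=O)C(F)(F)F)C(C)(C)C
Why: Cyclic silylene formation bridges one phenol oxygen and the C1'' hydroxyl in a six-membered ring; the two phenols are equivalent by rotation about the C8–C1'' bond, so either choice gives the same compound and exactly one phenol (the future O1) stays free.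

Step 15
Reactants: 22 (4S)-2,2-di-tert-butyl-7-methoxy-4-[(2R,3E,6S)-6-(TBSO)-2,8-bis[4-(TBSO)phenyl]oct-3-en-1-yl]-4H-1,3,2-benzodioxasilin-5-ol; 11 allyl (3R)-3-hydroxy-3-[4-(TBSO)phenyl]propanoate
Product: 23 allyl (3S)-3-[4-(TBSO)phenyl]-3-aryloxypropanoate (aryl = the benzodioxasilin-5-yl unit of 22)
Conditions: PPh3, DIAD, toluene, 0 °C → rt
Reagents that add atoms: none
Why: Mitsunobu etherification, an SN2 displacement of the activated (R)-carbinol by the phenoxide with inversion, should set C2 as (S).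

Step 16
Reactants: 23 allyl (3S)-3-[4-(TBSO)phenyl]-3-aryloxypropanoate
Product: 24 (3S)-3-[4-(TBSO)phenyl]-3-aryloxypropanoic acid (aryl as in 23)
Conditions: Pd(PPh3)4 (5 mol%), morpholine, THF, rt; pH 5 buffer work-up
Reagents that add atoms: none
Why: Tsuji–Trost deallylation of the allyl ester releases the acid without hydroxide or fluoride, so the silyl ethers and the β-aryloxy stereocentre are kept.

Step 17
Reactants: 24 (3S)-3-[4-(TBSO)phenyl]-3-aryloxypropanoic acid
Product: 26 silylene-bridged tetrakis-TBS ether of the target (2S)-flavanone, via mixed trifluoroacetic anhydride 25 (not isolated)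
Conditions: (CF3CO)2O (1.2 equiv), CH2Cl2, −20 → 0 °C; then cold aq NaHCO3
Reagents that add atoms: none
Why: The acid and (CF3CO)2O give mixed anhydride 25, whose polarised acyl carbon C4 is attacked by C4a of ring A to give a Wheland intermediate that loses a proton; this is an intramolecular Friedel–Crafts acylation, the classical closure of 3-aryloxypropanoic acids to chroman-4-ones. Ring C closes in the 6-exo-trig mode. No stereocentre is formed: C2 is not touched, and because the manifold is cationic no enolate arises that could open ring C by β-elimination of O1, so the (S)-configuration from step 15 should be kept. Regiochemistry needs no extra control: the three-atom tether from O1 reaches only C4a, C8 is blocked by the side chain, and C4a is ortho to O1 and to the C5 methoxy group and para to O7. The three silyloxyphenyl rings are less nucleophilic, and attack on ring B would need a five-membered closure at a carbon meta to its oxygen. The silylene ring keeps O7 and the C1'' oxygen out of the reaction, and the limited amount of anhydride disfavours trifluoroacetylation at C6.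

Step 18
Reactants: 26 silylene-bridged tetrakis-TBS ether of the target (2S)-flavanone
Product: 27 (2S)-7-hydroxy-8-[(1S,3R,4E,7S)-1,7-dihydroxy-3,9-bis(4-hydroxyphenyl)non-4-en-1-yl]-2-(4-hydroxyphenyl)-5-methoxychroman-4-one (target)
Conditions: HF·pyridine, excess pyridine, THF, 0 °C → rt
Reagents that add atoms: none
Why: Fluoride-mediated global desilylation should cleave the silylene ring and the four TBS ethers in a buffered medium, without the base that would open ring C or the strong acid that would ionise C1''.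

**Compound list**

1 | methyl 3-(4-hydroxyphenyl)propanoate | COC(=O)CCc1ccc(O)cc1 | starting material
2 | methyl 3-[4-(tert-butyldimethylsilyloxy)phenyl]propanoate | COC(=O)CCc1ccc(O[Si](C)(C)C(C)(C)C)cc1 | intermediate
3 | 3-[4-(tert-butyldimethylsilyloxy)phenyl]propanal | O=CCCc1ccc(O[Si](C)(C)C(C)(C)C)cc1 | intermediate
4 | (3S)-1-[4-(tert-butyldimethylsilyloxy)phenyl]hex-5-yn-3-ol | C#CC[C@@H](O)CCc1ccc(O[Si](C)(C)C(C)(C)C)cc1 | intermediate
5 | (3S)-3-(tert-butyldimethylsilyloxy)-1-[4-(tert-butyldimethylsilyloxy)phenyl]hex-5-yne | C#CC[C@@H](O[Si](C)(C)C(C)(C)C)CCc1ccc(O[Si](C)(C)C(C)(C)C)cc1 | intermediate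
6 | 2-[(1E,4S)-4-(TBSO)-6-[4-(TBSO)phenyl]hex-1-en-1-yl]-1,3,2-benzodioxaborole | B1(/C=C/C[C@@H](O[Si](C)(C)C(C)(C)C)CCc2ccc(O[Si](C)(C)C(C)(C)C)cc2)Oc2ccccc2O1 | intermediate
7 | [(1E,4S)-4-(TBSO)-6-[4-(TBSO)phenyl]hex-1-en-1-yl]boronic acid | OB(O)/C=C/C[C@@H](O[Si](C)(C)C(C)(C)C)CCc1ccc(O[Si](C)(C)C(C)(C)C)cc1 | intermediate
8 | methyl 3-(4-hydroxyphenyl)-3-oxopropanoate | COC(=O)CC(=O)c1ccc(O)cc1 | starting material
9 | allyl 3-(4-hydroxyphenyl)-3-oxopropanoate | C=CCOC(=O)CC(=O)c1ccc(O)cc1 | intermediate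
10 | allyl 3-[4-(tert-butyldimethylsilyloxy)phenyl]-3-oxopropanoate | C=CCOC(=O)CC(=O)c1ccc(O[Si](C)(C)C(C)(C)C)cc1 | intermediate
11 | allyl (3R)-3-hydroxy-3-[4-(tert-butyldimethylsilyloxy)phenyl]propanoate | C=CCOC(=O)C[C@@H](O)c1ccc(O[Si](C)(C)C(C)(C)C)cc1 | intermediate
12 | 1-(2,6-dihydroxy-4-methoxyphenyl)ethanone (2',6'-dihydroxy-4'-methoxyacetophenone) | CC(=O)c1c(O)cc(OC)cc1O | starting material
13 | 1-[2,6-bis(allyloxy)-4-methoxyphenyl]ethanone | CC(=O)c1c(OCC=C)cc(OC)cc1OCC=C | intermediate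
14 | 4-(tert-butyldimethylsilyloxy)benzaldehyde | O=Cc1ccc(O[Si](C)(C)C(C)(C)C)cc1 | starting material
15 | lithium 1-[2,6-bis(allyloxy)-4-methoxyphenyl]ethenolate | [Li+].[O-]C(=C)c1c(OCC=C)cc(OC)cc1OCC=C | intermediate
16 | lithium 3-[2,6-bis(allyloxy)-4-methoxyphenyl]-3-oxo-1-[4-(TBSO)phenyl]propan-1-olate (racemic) | [Li+].[O-]C(CC(=O)c1c(OCC=C)cc(OC)cc1OCC=C)c1ccc(O[Si](C)(C)C(C)(C)C)cc1 | intermediate
17 | 3-[2,6-bis(allyloxy)-4-methoxyphenyl]-3-oxo-1-[4-(TBSO)phenyl]propyl methanesulfonate (racemic) | CS(=O)(=O)OC(CC(=O)c1c(OCC=C)cc(OC)cc1OCC=C)c1ccc(O[Si](C)(C)C(C)(C)C)cc1 | intermediate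
18 | (2E)-1-[2,6-bis(allyloxy)-4-methoxyphenyl]-3-[4-(TBSO)phenyl]prop-2-en-1-one | COc1cc(OCC=C)c(C(=O)/C=C/c2ccc(O[Si](C)(C)C(C)(C)C)cc2)c(OCC=C)c1 | intermediate
19 | (3R,4E,7S)-1-[2,6-bis(allyloxy)-4-methoxyphenyl]-7-(TBSO)-3,9-bis[4-(TBSO)phenyl]non-4-en-1-one | COc1cc(OCC=C)c(C(=O)C[C@H](/C=C/C[C@@H](O[Si](C)(C)C(C)(C)C)CCc2ccc(O[Si](C)(C)C(C)(C)C)cc2)c2ccc(O[Si](C)(C)C(C)(C)C)cc2)c(OCC=C)c1 | intermediate
20 | (1S,3R,4E,7S)-1-[2,6-bis(allyloxy)-4-methoxyphenyl]-7-(TBSO)-3,9-bis[4-(TBSO)phenyl]non-4-en-1-ol | COc1cc(OCC=C)c([C@@H](O)C[C@H](/C=C/C[C@@H](O[Si](C)(C)C(C)(C)C)CCc2ccc(O[Si](C)(C)C(C)(C)C)cc2)c2ccc(O[Si](C)(C)C(C)(C)C)cc2)c(OCC=C)c1 | intermediate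
21 | 2-[(1S,3R,4E,7S)-1-hydroxy-7-(TBSO)-3,9-bis[4-(TBSO)phenyl]non-4-en-1-yl]-5-methoxybenzene-1,3-diol | COc1cc(O)c([C@@H](O)C[C@H](/C=C/C[C@@H](O[Si](C)(C)C(C)(C)C)CCc2ccc(O[Si](C)(C)C(C)(C)C)cc2)c2ccc(O[Si](C)(C)C(C)(C)C)cc2)c(O)c1 | intermediate
22 | (4S)-2,2-di-tert-butyl-7-methoxy-4-[(2R,3E,6S)-6-(TBSO)-2,8-bis[4-(TBSO)phenyl]oct-3-en-1-yl]-4H-1,3,2-benzodioxasilin-5-ol | COc1cc(O[Si]3(C(C)(C)C)C(C)(C)C)c([C@@H](O3)C[C@H](/C=C/C[C@@H](O[Si](C)(C)C(C)(C)C)CCc2ccc(O[Si](C)(C)C(C)(C)C)cc2)c2ccc(O[Si](C)(C)C(C)(C)C)cc2)c(O)c1 | intermediate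
23 | allyl (3S)-3-[4-(TBSO)phenyl]-3-{[(4S)-2,2-di-tert-butyl-7-methoxy-4-[(2R,3E,6S)-6-(TBSO)-2,8-bis[4-(TBSO)phenyl]oct-3-en-1-yl]-4H-1,3,2-benzodioxasilin-5-yl]oxy}propanoate | COc1cc(O[Si]3(C(C)(C)C)C(C)(C)C)c([C@@H](O3)C[C@H](/C=C/C[C@@H](O[Si](C)(C)C(C)(C)C)CCc2ccc(O[Si](C)(C)C(C)(C)C)cc2)c2ccc(O[Si](C)(C)C(C)(C)C)cc2)c(O[C@@H](CC(=O)OCC=C)c2ccc(O[Si](C)(C)C(C)(C)C)cc2)c1 | intermediate
24 | (3S)-3-[4-(TBSO)phenyl]-3-{[benzodioxasilin-5-yl as in 23]oxy}propanoic acid | COc1cc(O[Si]3(C(C)(C)C)C(C)(C)C)c([C@@H](O3)C[C@H](/C=C/C[C@@H](O[Si](C)(C)C(C)(C)C)CCc2ccc(O[Si](C)(C)C(C)(C)C)cc2)c2ccc(O[Si](C)(C)C(C)(C)C)cc2)c(O[C@@H](CC(=O)O)c2ccc(O[Si](C)(C)C(C)(C)C)cc2)c1 | intermediate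
25 | mixed anhydride of acid 24 with trifluoroacetic acid | COc1cc(O[Si]3(C(C)(C)C)C(C)(C)C)c([C@@H](O3)C[C@H](/C=C/C[C@@H](O[Si](C)(C)C(C)(C)C)CCc2ccc(O[Si](C)(C)C(C)(C)C)cc2)c2ccc(O[Si](C)(C)C(C)(C)C)cc2)c(O[C@@H](CC(=O)OC(=O)C(F)(F)F)c2ccc(O[Si](C)(C)C(C)(C)C)cc2)c1 | intermediate
26 | target (2S)-flavanone with O7 and the C1'' oxygen joined by Si(t-Bu)2 and the 4'-OH, both side-chain phenols and C7''–OH as TBS ethers | COc1cc(O[Si]3(C(C)(C)C)C(C)(C)C)c([C@@H](O3)C[C@H](/C=C/C[C@@H](O[Si](C)(C)C(C)(C)C)CCc2ccc(O[Si](C)(C)C(C)(C)C)cc2)c2ccc(O[Si](C)(C)C(C)(C)C)cc2)c2c1C(=O)C[C@@H](c1ccc(O[Si](C)(C)C(C)(C)C)cc1)O2 | intermediate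
27 | (2S)-7-hydroxy-8-[(1S,3R,4E,7S)-1,7-dihydroxy-3,9-bis(4-hydroxyphenyl)non-4-en-1-yl]-2-(4-hydroxyphenyl)-5-methoxychroman-4-one | COc1cc(O)c([C@@H](O)C[C@H](/C=C/C[C@@H](O)CCc2ccc(O)cc2)c2ccc(O)cc2)c2c1C(=O)C[C@@H](c1ccc(O)cc1)O2 | target

**Step count**

Total: 18 steps. Longest linear sequence: 13 steps (steps 1–5, then 11–18).

**Steps most likely to fail, each with a fallback**

Step 15 (Mitsunobu etherification). The activated carbinol may undergo β-elimination to the cinnamate ester, may partly ionise at the electron-rich benzylic carbon with erosion of configuration, or may react slowly with the ortho-substituted phenol. The fallback forms the O1–C2 bond by catalyst-controlled allylic substitution instead of SN2 inversion. It sets out from 22: its lithium phenoxide is allylated with (E)-3-[4-(TBSO)phenyl]prop-2-en-1-yl methyl carbonate F1 (from the corresponding cinnamyl alcohol and methyl chloroformate) under [Ir(cod)Cl]2/Feringa-type phosphoramidite catalysis (branched-selective Hartwig–Helmchen allylic etherification, ligand enantiomer chosen for the (S)-ether) to give the branched allyl aryl ether F2. 9-BBN hydroborates only the monosubstituted alkene, and NaBO3·4H2O oxidation gives the primary alcohol F3. TEMPO/PhI(OAc)2 in wet MeCN oxidises it to acid 24, where the route is rejoined.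

Step 12 (CBS reduction). Facial discrimination may be poor, or the reduction slow, because both flanks of the carbonyl are large (a di-ortho-substituted aryl ring against a branched chain). The fallback sets out from 19: both allyl groups are removed first (Pd(PPh3)4, morpholine) to give the 2,6-dihydroxyaryl ketone F4, in which hydrogen bonding from the ortho-hydroxyl groups holds the carbonyl in the ring plane. Transfer hydrogenation with RuCl[(S,S)-TsDPEN](p-cymene) in HCO2H/Et3N, a reaction known to work well on o-hydroxyaryl ketones, should then give triol 21 directly, where the route is rejoined (step 13 is no longer needed).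

Step 17 (ring closure). Trifluoroacetic acid may ionise the C1''–O or O1–C2 benzylic bond before the ring closes, or the anhydride may trifluoroacetylate C6. The fallback replaces the acylium manifold by a base-buffered iminium manifold. It sets out from 24, which is coupled with dimethylamine (Me2NH·HCl, EDC·HCl, HOBt, i-Pr2NEt) to the N,N-dimethylamide F5. Tf2O with 2,6-di-tert-butyl-4-methylpyridine in CH2Cl2 (−78 → 0 °C) activates the amide as its O-triflyl iminium ion, which closes onto C4a in a Vilsmeier–Haack-type cyclisation to the cyclic iminium triflate F6. Hydrolysis in THF/acetate buffer (pH 5) should give 26, where the route is rejoined.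

**Further compounds**

F1 | step 15 | (E)-3-[4-(tert-butyldimethylsilyloxy)phenyl]prop-2-en-1-yl methyl carbonate | COC(=O)OC/C=C/c1ccc(O[Si](C)(C)C(C)(C)C)cc1
F2 | step 15 | (S)-1-[4-(TBSO)phenyl]prop-2-en-1-yl ether of phenol 22 | COc1cc(O[Si]3(C(C)(C)C)C(C)(C)C)c([C@@H](O3)C[C@H](/C=C/C[C@@H](O[Si](C)(C)C(C)(C)C)CCc2ccc(O[Si](C)(C)C(C)(C)C)cc2)c2ccc(O[Si](C)(C)C(C)(C)C)cc2)c(O[C@@H](C=C)c2ccc(O[Si](C)(C)C(C)(C)C)cc2)c1
F3 | step 15 | (3S)-3-[4-(TBSO)phenyl]-3-aryloxypropan-1-ol (aryl as in 23) | COc1cc(O[Si]3(C(C)(C)C)C(C)(C)C)c([C@@H](O3)C[C@H](/C=C/C[C@@H](O[Si](C)(C)C(C)(C)C)CCc2ccc(O[Si](C)(C)C(C)(C)C)cc2)c2ccc(O[Si](C)(C)C(C)(C)C)cc2)c(O[C@@H](CCO)c2ccc(O[Si](C)(C)C(C)(C)C)cc2)c1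
F4 | step 12 | (3R,4E,7S)-1-(2,6-dihydroxy-4-methoxyphenyl)-7-(TBSO)-3,9-bis[4-(TBSO)phenyl]non-4-en-1-one | COc1cc(O)c(C(=O)C[C@H](/C=C/C[C@@H](O[Si](C)(C)C(C)(C)C)CCc2ccc(O[Si](C)(C)C(C)(C)C)cc2)c2ccc(O[Si](C)(C)C(C)(C)C)cc2)c(O)c1
F5 | step 17 | N,N-dimethylamide of acid 24 | COc1cc(O[Si]3(C(C)(C)C)C(C)(C)C)c([C@@H](O3)C[C@H](/C=C/C[C@@H](O[Si](C)(C)C(C)(C)C)CCc2ccc(O[Si](C)(C)C(C)(C)C)cc2)c2ccc(O[Si](C)(C)C(C)(C)C)cc2)c(O[C@@H](CC(=O)N(C)C)c2ccc(O[Si](C)(C)C(C)(C)C)cc2)c1
F6 | step 17 | C4 N,N-dimethyliminium triflate of 26 | COc1cc(O[Si]3(C(C)(C)C)C(C)(C)C)c([C@@H](O3)C[C@H](/C=C/C[C@@H](O[Si](C)(C)C(C)(C)C)CCc2ccc(O[Si](C)(C)C(C)(C)C)cc2)c2ccc(O[Si](C)(C)C(C)(C)C)cc2)c2c1C(=[N+](C)C)C[C@@H](c1ccc(O[Si](C)(C)C(C)(C)C)cc1)O2.[O-]S(=O)(=O)C(F)(F)F
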